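**Retrosynthetic overview**
1. Target ⇐ Elbs persulfate oxidation of phenol 27 (sulfate enters para to OH) ⇐ methylenation and O‑demethylation/decarboxylation of cyclic β‑keto ester 24.
2. Ring A (formed last) ⇐ SnCl4 epoxide‑opening cyclization of acyclic epoxy β‑keto ester 23 ⇐ octalin acetaldehyde 15 + epoxy keto ester 21 (geraniol, Sharpless epoxidation, acetoacetate dianion).
3. Ring B (formed second) ⇐ catalytic asymmetric Diels–Alder of vinylcyclohexene 10 with methacrolein (sets the remote quaternary carbon), then acid isomerization of the alkene into the ring fusion.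
4. Ring C (first) ⇐ key step: enantioselective desymmetrizing reduction of the prochiral dione 3 (sets the benzylic quaternary carbon); the carbinol then relays to the secondary methyl by OH‑directed hydrogenation.
5. Dione 3 ⇐ 2‑methylcyclohexane‑1,3‑dione + 2‑methoxybenzyl chloride; the arene is carried as its methyl ether throughout.

Assumption: the antipodes named for the two oxazaborolidine catalysts and the tartrate are those expected from their published facial models; the target is handled as its potassium salt until the last acidification.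

**Step 1**
Reactants: 1 2-methylcyclohexane-1,3-dione; 2 1-(chloromethyl)-2-methoxybenzene
Product: 3 2-(2-methoxybenzyl)-2-methylcyclohexane-1,3-dione
Conditions: NaOH (1.0 equiv), Bu4NI (10 mol %), H2O–dioxane, 40 °C
Reagents that add atoms: none
Why: C‑alkylation of the 1,3‑dione enolate by a reactive benzylic halide in water (iodide catalysis) beats O‑alkylation; the product is achiral with two enantiotopic carbonyls.

**Step 2**
Reactants: 3 2-(2-methoxybenzyl)-2-methylcyclohexane-1,3-dione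
Product: 4 (2S,3S)-3-hydroxy-2-(2-methoxybenzyl)-2-methylcyclohexan-1-one
Conditions: (R)-1-methyl-3,3-diphenyltetrahydro-1H,3H-pyrrolo[1,2-c][1,3,2]oxazaborole (20 mol %), catecholborane (1.2 equiv), N,N-diethylaniline, toluene, −60 °C
Reagents that add atoms: none
Why: Corey–Bakshi–Shibata reduction used as a desymmetrization: the catalyst selects one enantiotopic ketone and hydride enters anti to the benzyl group, which fixes the quaternary carbon and places OH cis to benzyl.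

**Step 3**
Reactants: 4 (2S,3S)-3-hydroxy-2-(2-methoxybenzyl)-2-methylcyclohexan-1-one
Product: 5 (1S,2R)-2-(2-methoxybenzyl)-2-methyl-3-methylidenecyclohexan-1-ol
Conditions: Zn, CH2Br2, TiCl4, THF–CH2Cl2, 0 °C to rt
Reagents that add atoms: dibromomethane BrCBr
Why: Takai–Lombardo methylenation is non‑basic, so the β‑hydroxy ketone cannot undergo retro‑aldol cleavage, and it converts hindered ketones next to quaternary carbons.

**Step 4**
Reactants: 5 (1S,2R)-2-(2-methoxybenzyl)-2-methyl-3-methylidenecyclohexan-1-ol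
Product: 6 (1S,2R,3S)-2-(2-methoxybenzyl)-2,3-dimethylcyclohexan-1-ol
Conditions: [Ir(cod)(PCy3)(py)]PF6 (5 mol %), H2 (1 atm), CH2Cl2, 0 °C to rt
Reagents that add atoms: none
Why: Hydroxyl‑directed hydrogenation (Stork–Crabtree): iridium bound to the homoallylic OH delivers H2 to the face syn to OH (the benzyl face), so the new methyl ends trans to benzyl and cis to the quaternary methyl.

**Step 5**
Reactants: 6 (1S,2R,3S)-2-(2-methoxybenzyl)-2,3-dimethylcyclohexan-1-ol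
Product: 7 (2R,3S)-2-(2-methoxybenzyl)-2,3-dimethylcyclohexan-1-one
Conditions: (n-Pr)4N[RuO4] (5 mol %), N-methylmorpholine N-oxide (1.5 equiv), 4 Å MS, CH2Cl2, rt
Reagents that add atoms: none
Why: Ley–Griffith oxidation of the secondary alcohol under neutral conditions; neither the α‑quaternary nor the β‑tertiary centre can epimerize.

**Step 6**
Reactants: 7 (2R,3S)-2-(2-methoxybenzyl)-2,3-dimethylcyclohexan-1-one
Product: 9 (5S,6R)-6-(2-methoxybenzyl)-5,6-dimethylcyclohex-1-en-1-yl trifluoromethanesulfonate, via potassium enolate 8 (not isolated)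
Conditions: KN(SiMe3)2, THF, −78 °C; then PhNTf2, −78 to 0 °C
Reagents that add atoms: N-phenylbis(trifluoromethanesulfonimide) O=S(=O)(N(c1ccccc1)S(=O)(=O)C(F)(F)F)C(F)(F)F
Why: Only one α‑carbon bears hydrogen, so enolization is regiospecific and O‑sulfonylation gives a single enol triflate.

**Step 7**
Reactants: 9 (5S,6R)-6-(2-methoxybenzyl)-5,6-dimethylcyclohex-1-en-1-yl trifluoromethanesulfonate
Product: 10 1-{[(1R,6S)-2-ethenyl-1,6-dimethylcyclohex-2-en-1-yl]methyl}-2-methoxybenzene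
Conditions: tributyl(ethenyl)stannane, Pd(PPh3)4 (5 mol %), LiCl, THF, 65 °C
Reagents that add atoms: tributyl(ethenyl)stannane C=C[Sn](CCCC)(CCCC)CCCC
Why: Stille coupling of the enol triflate gives the 1‑vinylcyclohexene; no stereocentre is touched.

**Step 8**
Reactants: 10 1-{[(1R,6S)-2-ethenyl-1,6-dimethylcyclohex-2-en-1-yl]methyl}-2-methoxybenzene; 11 2-methylprop-2-enal
Product: 12 (1S,5R,6S,8aR)-5-(2-methoxybenzyl)-1,5,6-trimethyl-1,2,3,5,6,7,8,8a-octahydronaphthalene-1-carbaldehyde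
Conditions: (S)-3,3-diphenyl-1-(2-methylphenyl)tetrahydro-1H,3H-pyrrolo[1,2-c][1,3,2]oxazaborole (20 mol %), Tf2NH (18 mol %), CH2Cl2, −78 to −40 °C
Reagents that add atoms: none
Why: Enantioselective Diels–Alder reaction under a cationic oxazaborolidine: the formyl‑bearing carbon bonds to the ring CH terminus (ortho rule) and the catalyst exposes the Re face of C‑2 of the enal, fixing the new quaternary carbon (1S) whichever diene face reacts; the ring‑fusion CH (drawn as the expected major epimer) is planarized in step 9.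

**Step 9**
Reactants: 12 (1S,5R,6S,8aR)-5-(2-methoxybenzyl)-1,5,6-trimethyl-1,2,3,5,6,7,8,8a-octahydronaphthalene-1-carbaldehyde
Product: 13 (1S,5R,6S)-5-(2-methoxybenzyl)-1,5,6-trimethyl-1,2,3,4,5,6,7,8-octahydronaphthalene-1-carbaldehyde
Conditions: TsOH·H2O (10 mol %), benzene, 60 °C
Reagents that add atoms: none
Why: Acid‑catalysed alkene isomerization: protonation gives the tertiary cation and loss of the ring‑fusion proton gives the tetrasubstituted alkene, the isomer obtained under acid in rearranged drimane systems with the same substitution; the aldehyde cannot enolize.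

**Step 10**
Reactants: 13 (1S,5R,6S)-5-(2-methoxybenzyl)-1,5,6-trimethyl-1,2,3,4,5,6,7,8-octahydronaphthalene-1-carbaldehyde
Product: 15 2-[(1R,5R,6S)-5-(2-methoxybenzyl)-1,5,6-trimethyl-1,2,3,4,5,6,7,8-octahydronaphthalen-1-yl]acetaldehyde, via enol ether 14 (not isolated)
Conditions: MeOCH2PPh3Cl, KN(SiMe3)2, THF, −78 to 0 °C; then 2 M HCl (aq), THF, rt
Reagents that add atoms: (methoxymethyl)triphenylphosphonium chloride COC[P+](c1ccccc1)(c1ccccc1)c1ccccc1.[Cl-]; water O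
Why: Wittig methoxymethylenation followed by enol ether hydrolysis (one‑carbon homologation); the stereocentres are not at the reacting carbon.

**Step 11**
Reactants: 16 geraniol
Product: 17 [(2S,3S)-3-methyl-3-(4-methylpent-3-en-1-yl)oxiran-2-yl]methanol
Conditions: Ti(OiPr)4 (5 mol %), L-(+)-diethyl tartrate (6 mol %), t-BuOOH, 4 Å MS, CH2Cl2, −20 °C
Reagents that add atoms: tert-butyl hydroperoxide CC(C)(C)OO
Why: Sharpless asymmetric epoxidation; the L‑tartrate complex delivers oxygen to the allylic alkene face that gives the (2S,3S)‑epoxide and leaves the remote alkene alone.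

**Step 12**
Reactants: 17 [(2S,3S)-3-methyl-3-(4-methylpent-3-en-1-yl)oxiran-2-yl]methanol
Product: 18 [(2S,3S)-3-methyl-3-(4-methylpent-3-en-1-yl)oxiran-2-yl]methyl 4-methylbenzenesulfonate
Conditions: TsCl, Et3N, 4-(dimethylamino)pyridine (5 mol %), CH2Cl2, 0 °C
Reagents that add atoms: 4-methylbenzenesulfonyl chloride Cc1ccc(cc1)S(Cl)(=O)=O
Why: Sulfonylation of the primary alcohol; the epoxide is untouched.

**Step 13**
Reactants: 18 [(2S,3S)-3-methyl-3-(4-methylpent-3-en-1-yl)oxiran-2-yl]methyl 4-methylbenzenesulfonate; 19 methyl 3-oxobutanoate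
Product: 21 methyl 5-[(2S,3S)-3-methyl-3-(4-methylpent-3-en-1-yl)oxiran-2-yl]-3-oxopentanoate, via dianion 20 (not isolated)
Conditions: 19, NaH, THF, 0 °C; n-BuLi, 0 °C; then 18, −20 to 0 °C
Reagents that add atoms: none
Why: Weiler dianion alkylation: the terminal carbanion displaces the primary tosylate by SN2 faster than it opens the trisubstituted epoxide; stereocentres are untouched.

**Step 14**
Reactants: 15 2-[(1R,5R,6S)-5-(2-methoxybenzyl)-1,5,6-trimethyl-1,2,3,4,5,6,7,8-octahydronaphthalen-1-yl]acetaldehyde; 21 methyl 5-[(2S,3S)-3-methyl-3-(4-methylpent-3-en-1-yl)oxiran-2-yl]-3-oxopentanoate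
Product: 23 methyl 2-{2-[(1R,5R,6S)-5-(2-methoxybenzyl)-1,5,6-trimethyl-1,2,3,4,5,6,7,8-octahydronaphthalen-1-yl]ethyl}-5-[(2S,3S)-3-methyl-3-(4-methylpent-3-en-1-yl)oxiran-2-yl]-3-oxopentanoate (both C-2 epimers), via alkylidene keto ester 22 (not isolated)
Conditions: L-proline (20 mol %), diethyl 2,6-dimethyl-1,4-dihydropyridine-3,5-dicarboxylate (1.2 equiv), EtOH, rt
Reagents that add atoms: none
Why: Knoevenagel condensation at the doubly activated methylene followed in the same flask by conjugate transfer hydrogenation from the Hantzsch ester (organocatalytic reductive alkylation), which prevents bis‑addition; the new centre is an epimer mixture erased in step 16.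

**Step 15**
Reactants: 23 methyl 2-{2-[(1R,5R,6S)-5-(2-methoxybenzyl)-1,5,6-trimethyl-1,2,3,4,5,6,7,8-octahydronaphthalen-1-yl]ethyl}-5-[(2S,3S)-3-methyl-3-(4-methylpent-3-en-1-yl)oxiran-2-yl]-3-oxopentanoate
Product: 24 methyl (2S,3S)-3-hydroxy-1-{2-[(1R,5R,6S)-5-(2-methoxybenzyl)-1,5,6-trimethyl-1,2,3,4,5,6,7,8-octahydronaphthalen-1-yl]ethyl}-2-methyl-2-(4-methylpent-3-en-1-yl)-6-oxocyclohexane-1-carboxylate (both C-1 epimers)
Conditions: SnCl4 (2 equiv), CH2Cl2, −78 to −40 °C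
Reagents that add atoms: none
Why: Lewis acid epoxide‑opening cyclization (6‑enolendo‑exo‑tet) of the tin‑chelated β‑keto ester enol onto the tertiary epoxide carbon, as with β‑keto ester terminators in cationic polyene cyclizations: anti opening inverts that carbon and retains the carbinol carbon, so the (E)‑derived (2S,3S)‑epoxide gives OH cis to methyl and trans to the homoprenyl group.

**Step 16**
Reactants: 24 methyl (2S,3S)-3-hydroxy-1-{2-[(1R,5R,6S)-5-(2-methoxybenzyl)-1,5,6-trimethyl-1,2,3,4,5,6,7,8-octahydronaphthalen-1-yl]ethyl}-2-methyl-2-(4-methylpent-3-en-1-yl)-6-oxocyclohexane-1-carboxylate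
Product: 26 (2S,3S,4S)-4-hydroxy-2-{2-[(1R,5R,6S)-5-(2-hydroxybenzyl)-1,5,6-trimethyl-1,2,3,4,5,6,7,8-octahydronaphthalen-1-yl]ethyl}-3-methyl-3-(4-methylpent-3-en-1-yl)cyclohexan-1-one, via keto acid 25 (not isolated)
Conditions: EtSNa (6 equiv), DMF, 140 °C; then 1 M HCl (aq), 40 °C
Reagents that add atoms: none
Why: Thiolate SN2 dealkylation removes both O‑methyl groups (Krapcho‑type ester cleavage and aryl methyl ether cleavage), the β‑keto acid loses CO2, and the enolizable ring carbon equilibrates to the equatorial side chain (cis to OH and to the axial methyl); the epimer ratio is expected to be modest and may need separation.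

**Step 17**
Reactants: 26 (2S,3S,4S)-4-hydroxy-2-{2-[(1R,5R,6S)-5-(2-hydroxybenzyl)-1,5,6-trimethyl-1,2,3,4,5,6,7,8-octahydronaphthalen-1-yl]ethyl}-3-methyl-3-(4-methylpent-3-en-1-yl)cyclohexan-1-one
Product: 27 2-{[(1R,2S,5R)-5-{2-[(1R,2S,3S)-3-hydroxy-2-methyl-6-methylidene-2-(4-methylpent-3-en-1-yl)cyclohexyl]ethyl}-1,2,5-trimethyl-1,2,3,4,5,6,7,8-octahydronaphthalen-1-yl]methyl}phenol
Conditions: Ph3PCH3Br (5 equiv), KOtBu (5 equiv), toluene, 80 °C
Reagents that add atoms: methyltriphenylphosphonium bromide C[P+](c1ccccc1)(c1ccccc1)c1ccccc1.[Br-]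
Why: Wittig methylenation of the hindered ketone with excess ylide (phenoxide and alkoxide form first); the basic medium keeps the α‑centre at its thermodynamic configuration.

**Step 18**
Reactants: 27 2-{[(1R,2S,5R)-5-{2-[(1R,2S,3S)-3-hydroxy-2-methyl-6-methylidene-2-(4-methylpent-3-en-1-yl)cyclohexyl]ethyl}-1,2,5-trimethyl-1,2,3,4,5,6,7,8-octahydronaphthalen-1-yl]methyl}phenol
Product: 29 4-hydroxy-3-{[(1R,2S,5R)-5-{2-[(1R,2S,3S)-3-hydroxy-2-methyl-6-methylidene-2-(4-methylpent-3-en-1-yl)cyclohexyl]ethyl}-1,2,5-trimethyl-1,2,3,4,5,6,7,8-octahydronaphthalen-1-yl]methyl}phenyl hydrogen sulfate, via dipotassium salt 28 (not isolated)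
Conditions: K2S2O8 (1.2 equiv), KOH (aq), pyridine–H2O, 5 to 20 °C, 24 h; then cold 1 M HCl to pH 2, n-BuOH extraction
Reagents that add atoms: potassium peroxodisulfate [K+].[K+].[O-]S(=O)(=O)OOS(=O)(=O)[O-]
Why: Elbs persulfate oxidation: the phenolate attacks the peroxide oxygen through its para carbon and the cyclohexadienone rearomatizes, so the sulfate ester is placed only para to the free OH, as in the target; isolated alkenes and the secondary alcohol are not expected to react at 20 °C.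

**Compound list**
1 | 2-methylcyclohexane-1,3-dione | CC1C(=O)CCCC1=O | starting material
2 | 1-(chloromethyl)-2-methoxybenzene (2-methoxybenzyl chloride) | COc1ccccc1CCl | starting material
3 | 2-(2-methoxybenzyl)-2-methylcyclohexane-1,3-dione | COc1ccccc1CC1(C)C(=O)CCCC1=O | intermediate
4 | (2S,3S)-3-hydroxy-2-(2-methoxybenzyl)-2-methylcyclohexan-1-one | O[C@H]1CCCC(=O)[C@@]1(C)Cc1ccccc1OC | intermediate
5 | (1S,2R)-2-(2-methoxybenzyl)-2-methyl-3-methylidenecyclohexan-1-ol | O[C@H]1CCCC(=C)[C@@]1(C)Cc1ccccc1OC | intermediate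
6 | (1S,2R,3S)-2-(2-methoxybenzyl)-2,3-dimethylcyclohexan-1-ol | O[C@H]1CCC[C@H](C)[C@@]1(C)Cc1ccccc1OC | intermediate
7 | (2R,3S)-2-(2-methoxybenzyl)-2,3-dimethylcyclohexan-1-one | O=C1CCC[C@H](C)[C@@]1(C)Cc1ccccc1OC | intermediate
8 | potassium (5S,6R)-6-(2-methoxybenzyl)-5,6-dimethylcyclohex-1-en-1-olate | [K+].[O-]C1=CCC[C@H](C)[C@@]1(C)Cc1ccccc1OC | intermediate
9 | (5S,6R)-6-(2-methoxybenzyl)-5,6-dimethylcyclohex-1-en-1-yl trifluoromethanesulfonate | O=S(=O)(OC1=CCC[C@H](C)[C@@]1(C)Cc1ccccc1OC)C(F)(F)F | intermediate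
10 | 1-{[(1R,6S)-2-ethenyl-1,6-dimethylcyclohex-2-en-1-yl]methyl}-2-methoxybenzene | C=CC1=CCC[C@H](C)[C@@]1(C)Cc1ccccc1OC | intermediate
11 | 2-methylprop-2-enal (methacrolein) | CC(=C)C=O | starting material
12 | (1S,5R,6S,8aR)-5-(2-methoxybenzyl)-1,5,6-trimethyl-1,2,3,5,6,7,8,8a-octahydronaphthalene-1-carbaldehyde | O=C[C@@]1(C)CCC=C2[C@H]1CC[C@H](C)[C@@]2(C)Cc1ccccc1OC | intermediate
13 | (1S,5R,6S)-5-(2-methoxybenzyl)-1,5,6-trimethyl-1,2,3,4,5,6,7,8-octahydronaphthalene-1-carbaldehyde | O=C[C@@]1(C)CCCC2=C1CC[C@H](C)[C@@]2(C)Cc1ccccc1OC | intermediate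
14 | 1-{[(1R,2S,5R)-5-(2-methoxyethenyl)-1,2,5-trimethyl-1,2,3,4,5,6,7,8-octahydronaphthalen-1-yl]methyl}-2-methoxybenzene (E/Z mixture) | COC=C[C@@]1(C)CCCC2=C1CC[C@H](C)[C@@]2(C)Cc1ccccc1OC | intermediate
15 | 2-[(1R,5R,6S)-5-(2-methoxybenzyl)-1,5,6-trimethyl-1,2,3,4,5,6,7,8-octahydronaphthalen-1-yl]acetaldehyde | O=CC[C@@]1(C)CCCC2=C1CC[C@H](C)[C@@]2(C)Cc1ccccc1OC | intermediate
16 | geraniol, (2E)-3,7-dimethylocta-2,6-dien-1-ol | CC(C)=CCC/C(C)=C/CO | starting material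
17 | [(2S,3S)-3-methyl-3-(4-methylpent-3-en-1-yl)oxiran-2-yl]methanol | OC[C@@H]1O[C@@]1(C)CCC=C(C)C | intermediate
18 | [(2S,3S)-3-methyl-3-(4-methylpent-3-en-1-yl)oxiran-2-yl]methyl 4-methylbenzenesulfonate | Cc1ccc(cc1)S(=O)(=O)OC[C@@H]1O[C@@]1(C)CCC=C(C)C | intermediate
19 | methyl 3-oxobutanoate | COC(=O)CC(C)=O | starting material
20 | sodium lithium dianion of methyl 3-oxobutanoate | [Na+].[Li+].[CH2-]C(=O)[CH-]C(=O)OC | intermediate
21 | methyl 5-[(2S,3S)-3-methyl-3-(4-methylpent-3-en-1-yl)oxiran-2-yl]-3-oxopentanoate | COC(=O)CC(=O)CC[C@@H]1O[C@@]1(C)CCC=C(C)C | intermediate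
22 | methyl 2-{2-[(1R,5R,6S)-5-(2-methoxybenzyl)-1,5,6-trimethyl-1,2,3,4,5,6,7,8-octahydronaphthalen-1-yl]ethylidene}-5-[(2S,3S)-3-methyl-3-(4-methylpent-3-en-1-yl)oxiran-2-yl]-3-oxopentanoate (E/Z mixture) | COC(=O)C(=CC[C@@]1(C)CCCC2=C1CC[C@H](C)[C@@]2(C)Cc1ccccc1OC)C(=O)CC[C@@H]1O[C@@]1(C)CCC=C(C)C | intermediate
23 | methyl 2-{2-[(1R,5R,6S)-5-(2-methoxybenzyl)-1,5,6-trimethyl-1,2,3,4,5,6,7,8-octahydronaphthalen-1-yl]ethyl}-5-[(2S,3S)-3-methyl-3-(4-methylpent-3-en-1-yl)oxiran-2-yl]-3-oxopentanoate (both C-2 epimers) | COC(=O)C(CC[C@@]1(C)CCCC2=C1CC[C@H](C)[C@@]2(C)Cc1ccccc1OC)C(=O)CC[C@@H]1O[C@@]1(C)CCC=C(C)C | intermediate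
24 | methyl (2S,3S)-3-hydroxy-1-{2-[(1R,5R,6S)-5-(2-methoxybenzyl)-1,5,6-trimethyl-1,2,3,4,5,6,7,8-octahydronaphthalen-1-yl]ethyl}-2-methyl-2-(4-methylpent-3-en-1-yl)-6-oxocyclohexane-1-carboxylate (both C-1 epimers) | O=C1CC[C@H](O)[C@@](C)(CCC=C(C)C)C1(C(=O)OC)CC[C@@]1(C)CCCC2=C1CC[C@H](C)[C@@]2(C)Cc1ccccc1OC | intermediate
25 | (2S,3S)-3-hydroxy-1-{2-[(1R,5R,6S)-5-(2-hydroxybenzyl)-1,5,6-trimethyl-1,2,3,4,5,6,7,8-octahydronaphthalen-1-yl]ethyl}-2-methyl-2-(4-methylpent-3-en-1-yl)-6-oxocyclohexane-1-carboxylic acid | O=C1CC[C@H](O)[C@@](C)(CCC=C(C)C)C1(C(=O)O)CC[C@@]1(C)CCCC2=C1CC[C@H](C)[C@@]2(C)Cc1ccccc1O | intermediate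
26 | (2S,3S,4S)-4-hydroxy-2-{2-[(1R,5R,6S)-5-(2-hydroxybenzyl)-1,5,6-trimethyl-1,2,3,4,5,6,7,8-octahydronaphthalen-1-yl]ethyl}-3-methyl-3-(4-methylpent-3-en-1-yl)cyclohexan-1-one | O=C1CC[C@H](O)[C@@](C)(CCC=C(C)C)[C@@H]1CC[C@@]1(C)CCCC2=C1CC[C@H](C)[C@@]2(C)Cc1ccccc1O | intermediate
27 | 2-{[(1R,2S,5R)-5-{2-[(1R,2S,3S)-3-hydroxy-2-methyl-6-methylidene-2-(4-methylpent-3-en-1-yl)cyclohexyl]ethyl}-1,2,5-trimethyl-1,2,3,4,5,6,7,8-octahydronaphthalen-1-yl]methyl}phenol | C=C1CC[C@H](O)[C@@](C)(CCC=C(C)C)[C@@H]1CC[C@@]1(C)CCCC2=C1CC[C@H](C)[C@@]2(C)Cc1ccccc1O | intermediate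
28 | dipotassium salt (phenoxide and aryl sulfate) of 29 | C=C1CC[C@H](O)[C@@](C)(CCC=C(C)C)[C@@H]1CC[C@@]1(C)CCCC2=C1CC[C@H](C)[C@@]2(C)Cc1cc(OS(=O)(=O)[O-])ccc1[O-].[K+].[K+] | intermediate
29 | 4-hydroxy-3-{[(1R,2S,5R)-5-{2-[(1R,2S,3S)-3-hydroxy-2-methyl-6-methylidene-2-(4-methylpent-3-en-1-yl)cyclohexyl]ethyl}-1,2,5-trimethyl-1,2,3,4,5,6,7,8-octahydronaphthalen-1-yl]methyl}phenyl hydrogen sulfate (CNP0426156.3) | C=C1CC[C@H](O)[C@@](C)(CCC=C(C)C)[C@@H]1CC[C@@]1(C)CCCC2=C1CC[C@H](C)[C@@]2(C)Cc1cc(OS(=O)(=O)O)ccc1O | target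

**Step count**
Total: 18 steps. Longest linear sequence: 15 steps (steps 1–10, then 14–18); steps 11–13 make the side fragment 21.

**Three steps most likely to fail**

Step 14 (one‑pot condensation/transfer hydrogenation): the β‑branched aldehyde may condense slowly and the alkylidene keto ester may add a second keto ester. The fallback sets out from 15 and returns at 23, replacing the condensation by an SN2 alkylation. NaBH4 in MeOH reduces 15 to 2-[(1R,5R,6S)-5-(2-methoxybenzyl)-1,5,6-trimethyl-1,2,3,4,5,6,7,8-octahydronaphthalen-1-yl]ethan-1-ol F1. I2, PPh3 and imidazole convert it into 1-{[(1R,2S,5R)-5-(2-iodoethyl)-1,2,5-trimethyl-1,2,3,4,5,6,7,8-octahydronaphthalen-1-yl]methyl}-2-methoxybenzene F2. The sodium enolate of 21 (NaH, THF–DMF, 40 °C) is then alkylated by F2 at the doubly activated carbon to give 23.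

Step 15 (ring A closure): a tertiary β‑keto ester carbon must attack a tertiary epoxide carbon, making two adjacent quaternary centres; O‑alkylation of the enol, chloride opening or epoxide rearrangement may win. The fallback sets out from 23 and returns at 26, removing the ester before cyclization so that a secondary carbon is the nucleophile. Me3SnOH (ClCH2CH2Cl, 80 °C) hydrolyses the ester and the keto acid loses CO2 to give 6-[(1R,5R,6S)-5-(2-methoxybenzyl)-1,5,6-trimethyl-1,2,3,4,5,6,7,8-octahydronaphthalen-1-yl]-1-[(2S,3S)-3-methyl-3-(4-methylpent-3-en-1-yl)oxiran-2-yl]hexan-3-one F3. TBSOTf and Et3N give the silyl enol ethers; the productive regioisomer is the tert-butyldimethylsilyl enol ether with the double bond toward the octalin side F4, while the other regioisomer cannot close a six‑membered ring and is hydrolysed back to F3. MeAlCl2 (CH2Cl2, −78 °C) then closes ring A to give, after aqueous work‑up, (2S,3S,4S)-4-hydroxy-2-{2-[(1R,5R,6S)-5-(2-methoxybenzyl)-1,5,6-trimethyl-1,2,3,4,5,6,7,8-octahydronaphthalen-1-yl]ethyl}-3-methyl-3-(4-methylpent-3-en-1-yl)cyclohexan-1-one F5. EtSNa in DMF at 140 °C cleaves the aryl methyl ether to give 26.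

Step 18 (Elbs oxidation): conversion is typically modest and the lipophilic phenolate may react sluggishly. The fallback sets out from 27 and returns at 29, going through the quinone. (KSO3)2NO in KH2PO4‑buffered aqueous acetone oxidizes the phenol to 2-{[(1R,2S,5R)-5-{2-[(1R,2S,3S)-3-hydroxy-2-methyl-6-methylidene-2-(4-methylpent-3-en-1-yl)cyclohexyl]ethyl}-1,2,5-trimethyl-1,2,3,4,5,6,7,8-octahydronaphthalen-1-yl]methyl}cyclohexa-2,5-diene-1,4-dione F6. Na2S2O4 reduces it to 2-{[(1R,2S,5R)-5-{2-[(1R,2S,3S)-3-hydroxy-2-methyl-6-methylidene-2-(4-methylpent-3-en-1-yl)cyclohexyl]ethyl}-1,2,5-trimethyl-1,2,3,4,5,6,7,8-octahydronaphthalen-1-yl]methyl}benzene-1,4-diol F7. One equivalent of SO3·pyridine (pyridine, −20 °C) sulfates the hydroxyl remote from the bulky benzylic substituent, and H+ exchange gives 29; regioselectivity here rests on sterics only.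

**Further compounds**
F1 | step 14 | 2-[(1R,5R,6S)-5-(2-methoxybenzyl)-1,5,6-trimethyl-1,2,3,4,5,6,7,8-octahydronaphthalen-1-yl]ethan-1-ol | OCC[C@@]1(C)CCCC2=C1CC[C@H](C)[C@@]2(C)Cc1ccccc1OC
F2 | step 14 | 1-{[(1R,2S,5R)-5-(2-iodoethyl)-1,2,5-trimethyl-1,2,3,4,5,6,7,8-octahydronaphthalen-1-yl]methyl}-2-methoxybenzene | ICC[C@@]1(C)CCCC2=C1CC[C@H](C)[C@@]2(C)Cc1ccccc1OC
F3 | step 15 | 6-[(1R,5R,6S)-5-(2-methoxybenzyl)-1,5,6-trimethyl-1,2,3,4,5,6,7,8-octahydronaphthalen-1-yl]-1-[(2S,3S)-3-methyl-3-(4-methylpent-3-en-1-yl)oxiran-2-yl]hexan-3-one | O=C(CCC[C@@]1(C)CCCC2=C1CC[C@H](C)[C@@]2(C)Cc1ccccc1OC)CC[C@@H]1O[C@@]1(C)CCC=C(C)C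
F4 | step 15 | tert-butyldimethylsilyl enol ether of F3 with the double bond toward the octalin side (E/Z mixture) | CC(C)(C)[Si](C)(C)OC(=CCC[C@@]1(C)CCCC2=C1CC[C@H](C)[C@@]2(C)Cc1ccccc1OC)CC[C@@H]1O[C@@]1(C)CCC=C(C)C
F5 | step 15 | (2S,3S,4S)-4-hydroxy-2-{2-[(1R,5R,6S)-5-(2-methoxybenzyl)-1,5,6-trimethyl-1,2,3,4,5,6,7,8-octahydronaphthalen-1-yl]ethyl}-3-methyl-3-(4-methylpent-3-en-1-yl)cyclohexan-1-one | O=C1CC[C@H](O)[C@@](C)(CCC=C(C)C)[C@@H]1CC[C@@]1(C)CCCC2=C1CC[C@H](C)[C@@]2(C)Cc1ccccc1OC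
F6 | step 18 | 2-{[(1R,2S,5R)-5-{2-[(1R,2S,3S)-3-hydroxy-2-methyl-6-methylidene-2-(4-methylpent-3-en-1-yl)cyclohexyl]ethyl}-1,2,5-trimethyl-1,2,3,4,5,6,7,8-octahydronaphthalen-1-yl]methyl}cyclohexa-2,5-diene-1,4-dione | C=C1CC[C@H](O)[C@@](C)(CCC=C(C)C)[C@@H]1CC[C@@]1(C)CCCC2=C1CC[C@H](C)[C@@]2(C)CC1=CC(=O)C=CC1=O
F7 | step 18 | 2-{[(1R,2S,5R)-5-{2-[(1R,2S,3S)-3-hydroxy-2-methyl-6-methylidene-2-(4-methylpent-3-en-1-yl)cyclohexyl]ethyl}-1,2,5-trimethyl-1,2,3,4,5,6,7,8-octahydronaphthalen-1-yl]methyl}benzene-1,4-diol | C=C1CC[C@H](O)[C@@](C)(CCC=C(C)C)[C@@H]1CC[C@@]1(C)CCCC2=C1CC[C@H](C)[C@@]2(C)Cc1cc(O)ccc1O
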